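# Proposal: total synthesis of CNP0261293.4 through a hydroxyl-delivered cyclopropane as latent C10 methyl

## The problem

Target **47** is a single cyclohexane ring, numbered here as an elemane. C10 is quaternary (vinyl C1=C2 and methyl C14), C9 is a methylene, C8 carries the (Z)-4-acetoxy-2-methylbut-2-enoate, C7 the acrylic acid C11(=C13)–C12, C6 a free hydroxyl and C5 the 3-hydroxyprop-1-en-2-yl group C4(=C3)–C15. There is no second ring to lean on, so all five stereocentres (C5, C6, C7, C8, C10) must be set on the monocycle or brought in from an open chain.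

C14, the C5 side chain, O6 and O8 lie on one face; the C7 side chain and the vinyl group lie on the other. In the chair, O6, the C7 chain and O8 are equatorial, and the C5 chain and the vinyl group are axial.

The C5/C6 pair (cis) can be made acyclically and then used as the source of all further control. O6 fixes O8 (1,3-cis) in a hydride reduction, O8 fixes C10, and C7 only has to end trans to both oxygen neighbours, the kinetically and thermodynamically preferred position.

The hard centre is C10. Its methyl group is cis to the adjacent C5 substituent, so a conjugate addition to a C9=C10 enone, which enters anti to C5, would give the wrong epimer.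

The sensitive groups are:
- the Z-enoate with its allylic acetate (Z-to-E isomerisation, butenolide formation, loss of acetate to base or hydride);
- the α-methylene acid (Michael acceptor);
- the γ-hydroxy acid pair O6/C12 (lactonisation).

These allow no base, hydride, ylide or strong acid at the end.

The enabling feature is that C14 is cis to O8 across C9. A C8 hydroxyl on a C9=C10 cyclohexenol can hand a CH2 group to both alkene carbons from its own face. The C9–C14 bond made in this way is the exocyclic bond of a cyclopropyl ketone, which electron transfer cuts again to leave C14 as the methyl group.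

## Retrosynthesis

**Unveiling (47 ⇐ 45 ⇐ 44).** No skeletal bond is cut. The acid is carried as a tert-butyl ester and O6 as a silyl ether. The order is fluoride first (**44** to **45**), silyl triflate last (**45** to **47**). In this order the free γ-hydroxy acid only appears in a mildly acidic aqueous work-up and never meets HF or base.

**C15–O (44 ⇐ 43).** The allylic hydroxyl is introduced by C–H oxidation of an isopropenyl group. Carrying a protected CH2OH from the ester stage would need a third, orthogonal silyl group and would interfere with the selective desilylation at C1. The isopropenyl group is inert to every step in between, and in **43** it is the only electron-rich alkene that has allylic hydrogens.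

**C8–O acyl bond (43 ⇐ 36 + 41).** The ester is cut next, because the acetoxy enoate survives neither enolate, hydride nor ylide chemistry. Acid **41** comes from the PMB ester **40** and this from butenolide **37**, whose ring supplies the Z geometry. What is asked of the forward step is acylation of a hindered equatorial alcohol without Z-to-E isomerisation.

**C11=C13, C1=C2 and the C8 carbinol (36 ⇐ 33 ⇐ 32 ⇐ 31 ⇐ 30 ⇐ 29).** The exocyclic methylene comes from a Mannich/elimination sequence on the ester arm of **33**, and the vinyl group from aldehyde **32** by Wittig methylenation. The C8 alcohol of **31** is made from ketone **30** by hydride delivered from the axial C1 hydroxyl, which sits 1,3 above the carbonyl. This turns the group that would block the required axial attack into the group that performs it. A three-carbon acrylate cannot be attached to C7 by enolate chemistry in one piece, because C11 is sp2; hence the two-stage arm.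

**C9–C14 and C7–C11 (29 ⇐ 28 ⇐ 25 + 26).** Reconnecting C14 to C9 leads to cyclopropyl ketone **28**. The same ketone is the best place to attach the C7 arm. In **25** the flank at C9 is a cyclopropane carbon and cannot enolise, so alkylation with **26** is regiospecific. After ring opening both C7 and C9 would compete.

**C4 side chain (25 ⇐ 24 ⇐ 23 ⇐ 21).** C4=C3 and C4–C15 are made from the ester of **21** (methyl ketone, then methylenation). This is done directly after the key step, when the ester is the only carbonyl group and no other alkene is present.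

**Key disconnection (21 ⇐ 18 + 19).** C9–C14 and C10–C14 are cut together. Methyl cuprate addition to enone **17** would be shorter, but would place the methyl group trans to the C5 substituent. Delivery of CH2 from the C8 alkoxide of **18** gives the cis arrangement. The precursor is a cyclohexenol with three stereocentres and no quaternary carbon.

**Ring (18 ⇐ 17 ⇐ 16 ⇐ 15 ⇐ 14 ⇐ 13 ⇐ 12).** The C8 carbinol comes from 1,2-reduction of enone **17**, controlled by O6. C9=C10 is closed by ring-closing metathesis of vinyl ketone **16**, which is reached from the PMB ether **12** by deprotection, oxidation, vinyl addition and oxidation.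

**C5–C6 (12 ⇐ 11 ⇐ 10 ⇐ 7 + 8; 7 ⇐ 4 + 5; 4 ⇐ 3 ⇐ 2 ⇐ 1).** With C4 as the acyl carbon, the syn-aldol relationship equals the cis relationship of the C4 chain and O6 on the ring. An auxiliary-controlled boron aldol of imide **7** with aldehyde **8** therefore sets both centres absolutely. The imide is made from acid **4** and oxazolidinone **5**; **4** derives from itaconate **1** by reduction of the conjugated acid, silylation and saponification.

## Roads not taken

**Alternative 1:** The ring would be cut at C5–C10 and C8–C9 and made by a Diels–Alder reaction of methyl coumalate A1 (diene) with the 1,1-disubstituted alkene of isoprene A2, giving the bridged lactone A3.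
- Merits: one step from two commodity chemicals forms the carbocycle and the quaternary C10. The lactone bridge ties O8 and C4 to the same face, as the target requires. C4 arrives as a carboxyl carbon and C7 already carries an ester. In step economy up to the ring this road is clearly better than the chosen one, which needs thirteen steps to reach **18**.
- Weak points: isoprene usually reacts as the diene, and here it must react as a dienophile through its more hindered alkene with one regiochemistry. The methyl/vinyl orientation at C10 rests on an endo/exo preference that is small for two groups of similar size. Adducts of this type undergo decarboxylative retro-cycloaddition at the temperatures the cycloaddition needs. The reaction gives a racemate unless a chiral catalyst is found. Afterwards C6 still has to be oxygenated cis to C5, C7 has to be set, and the C7 ester carbon has to be extended to the acrylate.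
- Comparison: the chosen plan is longer. What it sets against this is absolute control from a recoverable auxiliary and a C10 configuration fixed by an intramolecular delivery and not by a weak endo/exo bias.

**Alternative 2:** The ring would be cut at C6–C7. A chiral copper boryl complex would add boron to C8 of the enone aldehyde A4, and the copper enolate at C7 would close onto the C6 aldehyde to give the boronate aldol A5.
- Merits: one catalytic step creates the ring and three stereocentres (C6, C7, C8). Oxidation of the C–B bond gives O8 with retention, so the oxidation/reduction detour at C8 of the chosen plan is avoided; in that respect this road is better.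
- Weak points: A4 must already contain the vicinal pair C5/C10, including the quaternary centre, in an open chain. Its C5 is α to an aldehyde and doubly allylic, so it is prone to epimerisation. The catalyst has to override or match this substrate to give O6 cis to the C5 chain and C7 trans to both oxygen atoms. The acetyl group of A5 still has to become the acrylic acid, and the β-hydroxy ketone can undergo retro-aldol cleavage.
- Comparison: the ring closure is more elegant, but the hardest centre is moved into the acyclic precursor. The chosen plan sets C10 last, on a ring, from a neighbouring stereocentre.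

**Alternative 3:** The ring would be cut at C7–C8. CrCl2 (divalent chromium) would convert the allylic bromide of the bromo aldehyde A6 into an allylchromium species that adds through C7 to the C8 aldehyde, giving cyclohexanol A7.
- Merits: the ring closure delivers the α-methylene ester and a free C8 hydroxyl at once, ready for acylation. The C7 alkylation, the Mannich methylenation and the C8 redox steps of the chosen plan have no counterpart. For the late stage this road is as good as or better than the chosen one. Allylchromium additions through chair transition states usually give the anti (here trans C7/C8) product.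
- Weak points: A6 has to carry C5, C6 and the quaternary C10 with correct configuration in an open chain. The C10 problem is therefore moved upstream, not solved. The configuration of C7 relative to O6 depends on which chair closes. The product is a γ-hydroxy acrylate that can lactonise. Chromium is needed in excess.
- Comparison: the chosen plan pays with a longer end-game. It gains an acyclic stage that contains only one aldol-derived stereopair and no quaternary carbon, and every later centre is set on a ring by a neighbour.

Key step: step 14

Assumption: 4-methyl hydrogen itaconate is taken as the purchasable form of itaconic acid, and LDA, Me3SiCH2Li, n-BuLi and CH2=CHMgBr are used as commercial solutions.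

## Route

Step 1
Reactants: 1 4-methyl hydrogen itaconate
Product: 2 methyl 3-(hydroxymethyl)but-3-enoate
Conditions: BH3·SMe2, THF, −10 → 0 °C; MeOH quench
Reagents that add atoms: none
Why: Borane reduces a free carboxylic acid (through the acyloxyborane) much faster than a methyl ester or an electron-poor 1,1-disubstituted alkene, so a chemoselective acid-to-alcohol reduction is expected. The hydroxy ester is silylated at once because it can lactonise.

Step 2
Reactants: 2 methyl 3-(hydroxymethyl)but-3-enoate
Product: 3 methyl 3-[(tert-butyldimethylsilyloxy)methyl]but-3-enoate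
Conditions: TBSCl, imidazole, CH2Cl2, 0 °C → rt
Reagents that add atoms: tert-butyldimethylsilyl chloride, CC(C)(C)[Si](C)(C)Cl
Why: Standard silyl ether formation at a primary allylic alcohol; no stereocentre is involved.

Step 3
Reactants: 3 methyl 3-[(tert-butyldimethylsilyloxy)methyl]but-3-enoate
Product: 4 3-[(tert-butyldimethylsilyloxy)methyl]but-3-enoic acid
Conditions: LiOH, THF/H2O, 0 °C; then 1 M HCl to pH 4, 0 °C
Reagents that add atoms: lithium hydroxide, [Li+].[OH-]
Why: Saponification of an unhindered methyl ester at 0 °C should outrun base-induced migration of the β,γ-alkene into conjugation. Cold acidification to pH 4 spares the primary silyl ether.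

Step 4
Reactants: 4 3-[(tert-butyldimethylsilyloxy)methyl]but-3-enoic acid; 5 (R)-4-benzyloxazolidin-2-one
Product: 7 (R)-4-benzyl-3-{3-[(tert-butyldimethylsilyloxy)methyl]but-3-enoyl}oxazolidin-2-one, via mixed pivalic anhydride 6 (not isolated)
Conditions: PivCl, Et3N, THF, −20 °C; then 5 lithiated with n-BuLi, THF, −78 → 0 °C
Reagents that add atoms: none
Why: N-Acylation of the lithiated oxazolidinone by a mixed pivalic anhydride; attack occurs at the less hindered acyl carbon, and the low temperature prevents ketene formation and alkene migration.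

Step 5
Reactants: 7 (R)-4-benzyl-3-{3-[(tert-butyldimethylsilyloxy)methyl]but-3-enoyl}oxazolidin-2-one; 8 3-[(4-methoxybenzyl)oxy]propanal
Product: 10 (R)-4-benzyl-3-[(2R,3S)-3-hydroxy-5-(4-methoxybenzyloxy)-2-{3-[(tert-butyldimethylsilyl)oxy]prop-1-en-2-yl}pentanoyl]oxazolidin-2-one, via dibutylboron enolate 9 (not isolated)
Conditions: Bu2BOTf, i-Pr2NEt, CH2Cl2, −78 → 0 °C; 8, −78 → 0 °C; pH 7 buffer, MeOH, H2O2, 0 °C
Reagents that add atoms: none
Why: Evans syn-aldol: the (Z)-boron enolate reacts at its α-carbon through a closed Zimmerman–Traxler chair on the face away from the benzyl group. This sets C5 (R) and C6 (S) in one step, and the syn relationship becomes the cis relationship of the C4 chain and O6 on the ring.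

Step 6
Reactants: 10 aldol adduct
Product: 11 methyl (2R,3S)-3-hydroxy-5-(4-methoxybenzyloxy)-2-{3-[(tert-butyldimethylsilyl)oxy]prop-1-en-2-yl}pentanoate
Conditions: MeMgBr, MeOH (MeOMgBr), CH2Cl2, 0 °C
Reagents that add atoms: methanol, CO
Why: Transesterification with bromomagnesium methoxide cleaves the exocyclic imide carbonyl under chelation-assisted, weakly basic conditions that avoid retro-aldol cleavage and alkene migration; the auxiliary is recovered.

Step 7
Reactants: 11 β-hydroxy ester
Product: 12 methyl (2R,3S)-3-(tert-butyldimethylsilyloxy)-5-(4-methoxybenzyloxy)-2-{3-[(tert-butyldimethylsilyl)oxy]prop-1-en-2-yl}pentanoate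
Conditions: TBSOTf, 2,6-lutidine, CH2Cl2, −78 → 0 °C
Reagents that add atoms: tert-butyldimethylsilyl triflate, CC(C)(C)[Si](C)(C)OS(=O)(=O)C(F)(F)F
Why: Silyl ether formation at a hindered secondary alcohol with the silyl triflate; this removes the retro-aldol pathway for the steps that follow.

Step 8
Reactants: 12 PMB ether
Product: 13 methyl (2R,3S)-3-(tert-butyldimethylsilyloxy)-5-hydroxy-2-{3-[(tert-butyldimethylsilyl)oxy]prop-1-en-2-yl}pentanoate
Conditions: DDQ, CH2Cl2/pH 7 buffer, 0 °C
Reagents that add atoms: none
Why: Oxidative PMB ether cleavage by DDQ in buffered wet dichloromethane leaves the silyl ethers, the ester and the 1,1-disubstituted alkene untouched.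

Step 9
Reactants: 13 primary alcohol
Product: 14 methyl (2R,3S)-3-(tert-butyldimethylsilyloxy)-5-oxo-2-{3-[(tert-butyldimethylsilyl)oxy]prop-1-en-2-yl}pentanoate
Conditions: Dess–Martin periodinane, NaHCO3, CH2Cl2, 0 °C → rt
Reagents that add atoms: none
Why: Buffered Dess–Martin oxidation should give the β-silyloxy aldehyde without elimination, and it pre-empts δ-lactonisation of 13.

Step 10
Reactants: 14 aldehyde
Product: 15 methyl (2R,3S,5RS)-3-(tert-butyldimethylsilyloxy)-5-hydroxy-2-{3-[(tert-butyldimethylsilyl)oxy]prop-1-en-2-yl}hept-6-enoate (both C8 epimers)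
Conditions: CH2=CHMgBr, THF, −78 °C; NH4Cl quench at −78 °C
Reagents that add atoms: vinylmagnesium bromide, C=C[Mg]Br
Why: Grignard 1,2-addition to the aldehyde at −78 °C is much faster than attack on the hindered methyl ester. The C8 epimers are not separated because the centre is oxidised in the next step, and the cold quench keeps the alkoxide from closing a δ-lactone.

Step 11
Reactants: 15 allylic alcohol
Product: 16 methyl (2R,3S)-3-(tert-butyldimethylsilyloxy)-5-oxo-2-{3-[(tert-butyldimethylsilyl)oxy]prop-1-en-2-yl}hept-6-enoate
Conditions: Dess–Martin periodinane, NaHCO3, CH2Cl2, 0 °C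
Reagents that add atoms: none
Why: Dess–Martin oxidation of a secondary allylic alcohol to the vinyl ketone under neutral conditions.

Step 12
Reactants: 16 vinyl ketone
Product: 17 methyl (1R,6S)-6-(tert-butyldimethylsilyloxy)-2-[(tert-butyldimethylsilyloxy)methyl]-4-oxocyclohex-2-ene-1-carboxylate
Conditions: second-generation Grubbs catalyst (H2IMes)(PCy3)Cl2Ru=CHPh (cat.), CH2Cl2 (high dilution), 40 °C
Reagents that add atoms: none
Why: Ring-closing metathesis: the catalyst loads on the monosubstituted enone alkene and closes onto the 1,1-disubstituted alkene, forming C9=C10 of a six-membered enone with loss of ethene. High dilution suppresses dimerisation.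

Step 13
Reactants: 17 cyclohexenone
Product: 18 methyl (1R,4R,6S)-6-(tert-butyldimethylsilyloxy)-2-[(tert-butyldimethylsilyloxy)methyl]-4-hydroxycyclohex-2-ene-1-carboxylate (C8 hydroxyl cis to the C6 silyloxy group)
Conditions: NaBH4, CeCl3·7H2O, MeOH, −78 °C
Reagents that add atoms: none
Why: Luche 1,2-reduction: in the half-chair that keeps the C5 ester pseudoaxial (A1,2 strain with the C10 substituent) and the C6 silyloxy group pseudoequatorial, hydride adds axially to C8 on the face opposite to O6. The new hydroxyl is therefore cis to O6, as in cis-selective reductions of 5-substituted cyclohexenones.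

Step 14
Reactants: 18 cyclohexenol; 19 diiodomethane
Product: 21 methyl 5-(tert-butyldimethylsilyloxy)-1-[(tert-butyldimethylsilyloxy)methyl]-3-hydroxybicyclo[4.1.0]heptane-2-carboxylate... named by target atoms: bicyclo[4.1.0]heptan-2-ol with the cyclopropane CH2 (C14) bridging C9 and C10 cis to the C8 hydroxyl, via ethylzinc alkoxide 20 (not isolated)
Conditions: Et2Zn, CH2I2, CH2Cl2, −10 → 0 °C
Reagents that add atoms: none
Why: Hydroxyl-directed Simmons–Smith cyclopropanation in the Furukawa variant, the reaction established for cyclohex-2-en-1-ols. Et2Zn first converts the C8 hydroxyl into the ethylzinc alkoxide 20 and, with CH2I2, forms the carbenoid EtZnCH2I. The carbenoid is bound at the C8 oxygen and transfers CH2 to C9=C10 through the three-centre butterfly transition state, so C9–C14 and C10–C14 form in one concerted, suprafacial event; the three-membered ring is closed by a [2+1] addition and not by a stepwise cyclisation. Both new stereocentres, C9 and C10, are controlled by C8: CH2 can only arrive on the face that carries the oxygen, which puts C14 cis to O8 and hence cis to the C5 substituent. The selectivity needed is facial, in favour of the more hindered face next to the pseudoaxial C5 ester. It is secured by the covalent Zn–O tether, by the absence of any other alkene, by the C1 silyl ether being too hindered a ligand to deliver the reagent to the other face, and possibly by the ester carbonyl, which lies on the reacting face. The undirected background reaction of a trisubstituted alkene with an allylic silyloxymethyl group is slow and should not erode the result.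

Step 15
Reactants: 21 bicyclic hydroxy ester
Product: 23 the corresponding C5 methyl ketone (C4 acetyl, C8 hydroxyl free), via α-silyl ketone 22 (not isolated)
Conditions: Me3SiCH2Li (excess), THF/pentane, 0 °C → rt; then MeOH
Reagents that add atoms: (trimethylsilyl)methyllithium, [Li]C[Si](C)(C)C
Why: Ester-to-methyl-ketone conversion: addition of Me3SiCH2Li gives the α-silyl ketone, whose enolate (formed by a second equivalent) resists further addition, and methanol then removes the silyl group. The C8 alkoxide is a spectator, and C15 is introduced here.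

Step 16
Reactants: 23 methyl ketone
Product: 24 the C5 isopropenyl compound (C4=C3 installed; C8 hydroxyl free)
Conditions: Zn, CH2Br2, TiCl4, THF/CH2Cl2, 0 °C → rt
Reagents that add atoms: dibromomethane, BrCBr
Why: Lombardo methylenation is non-basic, tolerates free hydroxyl groups and converts hindered, enolisable ketones into 1,1-disubstituted alkenes; C5 should not epimerise and the C6 silyloxy group should not be eliminated.

Step 17
Reactants: 24 cyclopropyl carbinol
Product: 25 bicyclo[4.1.0]heptan-2-one (C8 ketone; cyclopropane, C5 isopropenyl and both silyl ethers unchanged)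
Conditions: Dess–Martin periodinane, NaHCO3, CH2Cl2, rt
Reagents that add atoms: none
Why: Dess–Martin oxidation of the secondary cyclopropyl carbinol; the isopropenyl group and the silyl ethers are inert.

Step 18
Reactants: 25 cyclopropyl ketone; 26 tert-butyl bromoacetate
Product: 28 C7-alkylated cyclopropyl ketone (CH2CO2t-Bu on C7, trans to the C6 silyloxy group), via lithium enolate 27 (not isolated)
Conditions: LDA, THF, −78 °C; 26, DMPU, −78 → −40 °C
Reagents that add atoms: none
Why: Kinetic lithium enolate alkylation: the ketone can only enolise toward C7 because C9 is a cyclopropane carbon. The electrophile enters on the face opposite to the C6 silyloxy group, the C5 substituent and the cyclopropane CH2, giving the C7 chain trans to O6, which is also the more stable epimer.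

Step 19
Reactants: 28 alkylated cyclopropyl ketone
Product: 29 cyclohexanone with quaternary C10 (CH3 and CH2OTBS), C7 CH2CO2t-Bu, C6 OTBS and C5 isopropenyl
Conditions: SmI2, THF/DMPU, t-BuOH, −78 → 0 °C
Reagents that add atoms: none
Why: Reductive cleavage of a cyclopropyl ketone: the ketyl formed by divalent samarium breaks the exocyclic C9–C14 bond, the one aligned with the ketyl π orbital. The primary radical is reduced and protonated to the C10 methyl, and the samarium enolate is protonated at C9, so C7 is not epimerised.

Step 20
Reactants: 29 ketone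
Product: 30 hydroxy ketone (C1 hydroxymethyl free, C6 silyl ether retained)
Conditions: HF·pyridine, pyridine, THF, 0 °C
Reagents that add atoms: none
Why: Fluoride-mediated desilylation: the primary C1 silyl ether is cleaved by buffered HF·pyridine well before the secondary C6 silyl ether, which is flanked by two branched carbons.

Step 21
Reactants: 30 hydroxy ketone
Product: 31 diol (C8 hydroxyl equatorial, cis to O6 and trans to the C7 chain; C1 hydroxymethyl)
Conditions: Me4NBH(OAc)3, MeCN/AcOH, −30 → 0 °C
Reagents that add atoms: none
Why: Hydroxyl-directed triacetoxyborohydride reduction (Saksena–Evans type): the axial C1 hydroxyl, 1,3-syn to the upper face of the C8 carbonyl, exchanges onto boron and delivers hydride to that face. Unbound reagent does not reduce ketones, so the equatorial C8 alcohol should result.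

Step 22
Reactants: 31 diol
Product: 32 hydroxy aldehyde (C1 aldehyde on C10; C8 hydroxyl free)
Conditions: TEMPO (cat.), PhI(OAc)2, CH2Cl2, rt
Reagents that add atoms: none
Why: Oxoammonium (TEMPO) oxidation is selective for the primary alcohol over the hindered secondary C8 hydroxyl. The aldehyde has no α-hydrogen and, being trans to O8, cannot form a lactol.

Step 23
Reactants: 32 hydroxy aldehyde
Product: 33 C10 vinyl compound (C8 hydroxyl free, C7 CH2CO2t-Bu)
Conditions: Ph3PCH3Br, KOt-Bu, THF, 0 °C
Reagents that add atoms: methyltriphenylphosphonium bromide, C[P+](c1ccccc1)(c1ccccc1)c1ccccc1.[Br-]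
Why: Wittig methylenation of a non-enolisable neopentyl aldehyde; excess ylide covers the C8 hydroxyl, and the tert-butyl ester resists both the ylide and the transient alkoxide.

Step 24
Reactants: 33 tert-butyl ester
Product: 36 tert-butyl acrylate (C11=C13 installed; C8 hydroxyl free), via Mannich base 34 (not isolated), via trimethylammonium iodide 35 (not isolated)
Conditions: LDA (2.5 equiv), THF, −78 °C; CH2=NMe2+ I−, −78 → 0 °C; NH4Cl; crude amine: MeI, MeOH, rt; NaHCO3 (aq), CH2Cl2, rt
Reagents that add atoms: N,N-dimethylmethyleneiminium iodide, C=[N+](C)C.[I-]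
Why: Ester α-methylenation by the Mannich route: the dianion (C8 alkoxide and ester enolate) is aminomethylated at C11, and quaternisation followed by mild base gives E1cB loss of trimethylamine. No ring stereocentre is involved, and a 5-endo oxa-Michael closure by O8 is disfavoured.

Step 25
Reactants: 37 3-methyl-2(5H)-furanone
Product: 40 4-methoxybenzyl (Z)-4-acetoxy-2-methylbut-2-enoate, via sodium hydroxy-enoate 38 (not isolated), via hydroxy PMB ester 39 (not isolated)
Conditions: NaOH (1 equiv), H2O, rt, freeze-drying; 4-MeOC6H4CH2Cl, Bu4NI (cat.), DMF, 0 °C → rt; Ac2O, pyridine, DMAP (cat.), 0 °C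
Reagents that add atoms: sodium hydroxide, [Na+].[OH-]; 4-methoxybenzyl chloride, COc1ccc(CCl)cc1; acetic anhydride, CC(=O)OC(C)=O
Why: Lactone hydrolysis, carboxylate O-alkylation and acetylation in one flask: the Z geometry is inherited from the ring. Alkylating (not acylating) the carboxylate avoids the activated acyl species that would re-close the butenolide, and the hydroxy ester is acetylated before it can relactonise.

Step 26
Reactants: 40 PMB ester
Product: 41 (Z)-4-acetoxy-2-methylbut-2-enoic acid
Conditions: TFA, anisole, CH2Cl2, 0 °C
Reagents that add atoms: none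
Why: Acidolysis of a PMB ester (SN1, cation trapped by anisole); the primary allylic acetate and the Z-alkene are stable to cold dilute TFA.

Step 27
Reactants: 36 C8 alcohol; 41 (Z)-4-acetoxy-2-methylbut-2-enoic acid
Product: 43 C8 (Z)-4-acetoxy-2-methylbut-2-enoate (tert-butyl acrylate, C6 silyl ether, C5 isopropenyl), via mixed trichlorobenzoic anhydride 42 (not isolated)
Conditions: 2,4,6-trichlorobenzoyl chloride, Et3N, toluene, rt; then 36, DMAP, toluene, rt → 40 °C
Reagents that add atoms: none
Why: Yamaguchi esterification: the preformed mixed anhydride acylates the hindered equatorial C8 hydroxyl under DMAP catalysis. This is the method of choice for (Z)-2-methylbut-2-enoates because it avoids the acid chloride and its Z-to-E isomerisation.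

Step 28
Reactants: 43 isopropenyl ester
Product: 44 allylic alcohol (C5 3-hydroxyprop-1-en-2-yl; C6 silyl ether, tert-butyl acrylate)
Conditions: SeO2 (cat.), t-BuOOH, CH2Cl2, 0 °C → rt
Reagents that add atoms: selenium dioxide, O=[Se]=O; tert-butyl hydroperoxide, CC(C)(C)OO
Why: Riley-type allylic oxidation (ene reaction, then 2,3-sigmatropic shift): the isopropenyl group is the only electron-rich alkene with allylic hydrogens, and its methyl group reacts in preference to the hindered tertiary C5–H. The vinyl group has no allylic hydrogen and the two conjugated esters are deactivated.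

Step 29
Reactants: 44 silyl ether
Product: 45 diol tert-butyl ester (C6 and C15 hydroxyls free)
Conditions: HF·pyridine (excess), THF, 0 °C → rt
Reagents that add atoms: none
Why: Fluoride-mediated cleavage of the hindered secondary silyl ether; the tert-butyl ester is inert to HF, so no free acid is present that could lactonise onto the liberated C6 hydroxyl.

Step 30
Reactants: 45 diol tert-butyl ester
Product: 47 target acid CNP0261293.4, via tris(trimethylsilyl) derivative 46 (not isolated)
Conditions: Me3SiOTf, 2,6-lutidine, CH2Cl2, 0 °C; then MeOH, aq. citric acid (pH 4), 0 °C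
Reagents that add atoms: none
Why: Silyl triflate-mediated dealkylation of the tert-butyl ester (loss of 2-methylpropene gives the silyl ester) with both hydroxyls transiently silylated. Mild methanolysis of the three Si–O bonds then releases the acid and both alcohols at about pH 4, which the acetate, the Z-enoate and the γ-hydroxy acid should tolerate.

## Compound list

1 | 4-methyl hydrogen itaconate | C=C(CC(=O)OC)C(=O)O | starting material
2 | methyl 3-(hydroxymethyl)but-3-enoate | C=C(CO)CC(=O)OC | intermediate
3 | methyl 3-[(tert-butyldimethylsilyloxy)methyl]but-3-enoate | C=C(CO[Si](C)(C)C(C)(C)C)CC(=O)OC | intermediate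
4 | 3-[(tert-butyldimethylsilyloxy)methyl]but-3-enoic acid | C=C(CO[Si](C)(C)C(C)(C)C)CC(=O)O | intermediate
5 | (R)-4-benzyloxazolidin-2-one | O=C1N[C@H](Cc2ccccc2)CO1 | starting material
6 | mixed anhydride of 4 with pivalic acid | C=C(CO[Si](C)(C)C(C)(C)C)CC(=O)OC(=O)C(C)(C)C | intermediate
7 | (R)-4-benzyl-3-{3-[(tert-butyldimethylsilyloxy)methyl]but-3-enoyl}oxazolidin-2-one | O=C1OC[C@@H](Cc2ccccc2)N1C(=O)CC(=C)CO[Si](C)(C)C(C)(C)C | intermediate
8 | 3-[(4-methoxybenzyl)oxy]propanal | COc1ccc(COCCC=O)cc1 | starting material
9 | (Z)-dibutylboron enolate of 7 | CCCCB(CCCC)O/C(=C\C(=C)CO[Si](C)(C)C(C)(C)C)N1C(=O)OC[C@H]1Cc1ccccc1 | intermediate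
10 | (R)-4-benzyl-3-[(2R,3S)-3-hydroxy-5-(4-methoxybenzyloxy)-2-{3-[(tert-butyldimethylsilyl)oxy]prop-1-en-2-yl}pentanoyl]oxazolidin-2-one | O=C1OC[C@@H](Cc2ccccc2)N1C(=O)[C@@H]([C@@H](O)CCOCc1ccc(OC)cc1)C(=C)CO[Si](C)(C)C(C)(C)C | intermediate
11 | methyl (2R,3S)-3-hydroxy-5-(4-methoxybenzyloxy)-2-{3-[(tert-butyldimethylsilyl)oxy]prop-1-en-2-yl}pentanoate | COC(=O)[C@@H]([C@@H](O)CCOCc1ccc(OC)cc1)C(=C)CO[Si](C)(C)C(C)(C)C | intermediate
12 | methyl (2R,3S)-3-(tert-butyldimethylsilyloxy)-5-(4-methoxybenzyloxy)-2-{3-[(tert-butyldimethylsilyl)oxy]prop-1-en-2-yl}pentanoate | COC(=O)[C@@H]([C@@H](O[Si](C)(C)C(C)(C)C)CCOCc1ccc(OC)cc1)C(=C)CO[Si](C)(C)C(C)(C)C | intermediate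
13 | methyl (2R,3S)-3-(tert-butyldimethylsilyloxy)-5-hydroxy-2-{3-[(tert-butyldimethylsilyl)oxy]prop-1-en-2-yl}pentanoate | COC(=O)[C@@H]([C@@H](O[Si](C)(C)C(C)(C)C)CCO)C(=C)CO[Si](C)(C)C(C)(C)C | intermediate
14 | methyl (2R,3S)-3-(tert-butyldimethylsilyloxy)-5-oxo-2-{3-[(tert-butyldimethylsilyl)oxy]prop-1-en-2-yl}pentanoate | COC(=O)[C@@H]([C@@H](O[Si](C)(C)C(C)(C)C)CC=O)C(=C)CO[Si](C)(C)C(C)(C)C | intermediate
15 | methyl (2R,3S,5RS)-3-(tert-butyldimethylsilyloxy)-5-hydroxy-2-{3-[(tert-butyldimethylsilyl)oxy]prop-1-en-2-yl}hept-6-enoate | COC(=O)[C@@H]([C@@H](O[Si](C)(C)C(C)(C)C)CC(O)C=C)C(=C)CO[Si](C)(C)C(C)(C)C | intermediate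
16 | methyl (2R,3S)-3-(tert-butyldimethylsilyloxy)-5-oxo-2-{3-[(tert-butyldimethylsilyl)oxy]prop-1-en-2-yl}hept-6-enoate | COC(=O)[C@@H]([C@@H](O[Si](C)(C)C(C)(C)C)CC(=O)C=C)C(=C)CO[Si](C)(C)C(C)(C)C | intermediate
17 | methyl (1R,6S)-6-(tert-butyldimethylsilyloxy)-2-[(tert-butyldimethylsilyloxy)methyl]-4-oxocyclohex-2-ene-1-carboxylate | CC(C)(C)[Si](C)(C)OCC1=CC(=O)C[C@H](O[Si](C)(C)C(C)(C)C)[C@@H]1C(=O)OC | intermediate
18 | methyl (1R,4R,6S)-6-(tert-butyldimethylsilyloxy)-2-[(tert-butyldimethylsilyloxy)methyl]-4-hydroxycyclohex-2-ene-1-carboxylate | CC(C)(C)[Si](C)(C)OCC1=C[C@H](O)C[C@H](O[Si](C)(C)C(C)(C)C)[C@@H]1C(=O)OC | intermediate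
19 | diiodomethane | ICI | starting material
20 | ethylzinc alkoxide of 18 (O8–Zn–Et) | CC(C)(C)[Si](C)(C)OCC1=C[C@H](O[Zn]CC)C[C@H](O[Si](C)(C)C(C)(C)C)[C@@H]1C(=O)OC | intermediate
21 | bicyclo[4.1.0]heptanol: cyclopropane CH2 (C14) on C9/C10 cis to the C8 hydroxyl; C10 CH2OTBS, C6 OTBS, C5 CO2Me | CC(C)(C)[Si](C)(C)OC[C@]12C[C@@H]2[C@H](O)C[C@H](O[Si](C)(C)C(C)(C)C)[C@@H]1C(=O)OC | intermediate
22 | α-trimethylsilyl ketone from 21 (C5 C(=O)CH2SiMe3) | CC(C)(C)[Si](C)(C)OC[C@]12C[C@@H]2[C@H](O)C[C@H](O[Si](C)(C)C(C)(C)C)[C@@H]1C(=O)C[Si](C)(C)C | intermediate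
23 | methyl ketone (C5 acetyl; C8 hydroxyl; cyclopropane) | CC(C)(C)[Si](C)(C)OC[C@]12C[C@@H]2[C@H](O)C[C@H](O[Si](C)(C)C(C)(C)C)[C@@H]1C(C)=O | intermediate
24 | isopropenyl cyclopropyl carbinol (C5 prop-1-en-2-yl; C8 hydroxyl) | CC(C)(C)[Si](C)(C)OC[C@]12C[C@@H]2[C@H](O)C[C@H](O[Si](C)(C)C(C)(C)C)[C@@H]1C(C)=C | intermediate
25 | bicyclo[4.1.0]heptan-2-one (C8 ketone; C5 isopropenyl) | CC(C)(C)[Si](C)(C)OC[C@]12C[C@@H]2C(=O)C[C@H](O[Si](C)(C)C(C)(C)C)[C@@H]1C(C)=C | intermediate
26 | tert-butyl bromoacetate | CC(C)(C)OC(=O)CBr | starting material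
27 | lithium enolate of 25 (C7=C8–OLi) | CC(C)(C)[Si](C)(C)OC[C@]12C[C@@H]2C(O[Li])=C[C@H](O[Si](C)(C)C(C)(C)C)[C@@H]1C(C)=C | intermediate
28 | C7-alkylated cyclopropyl ketone (C7 CH2CO2t-Bu trans to C6 OTBS) | CC(C)(C)[Si](C)(C)OC[C@]12C[C@@H]2C(=O)[C@@H](CC(=O)OC(C)(C)C)[C@H](O[Si](C)(C)C(C)(C)C)[C@@H]1C(C)=C | intermediate
29 | cyclohexanone with quaternary C10 (CH3 cis to the C5 isopropenyl; CH2OTBS), C7 CH2CO2t-Bu, C6 OTBS | CC(C)(C)[Si](C)(C)OC[C@@]1(C)CC(=O)[C@@H](CC(=O)OC(C)(C)C)[C@H](O[Si](C)(C)C(C)(C)C)[C@@H]1C(C)=C | intermediate
30 | hydroxy ketone (C10 CH2OH; C8 ketone) | OC[C@@]1(C)CC(=O)[C@@H](CC(=O)OC(C)(C)C)[C@H](O[Si](C)(C)C(C)(C)C)[C@@H]1C(C)=C | intermediate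
31 | diol (C10 CH2OH; C8 hydroxyl cis to O6, trans to the C7 chain) | OC[C@@]1(C)C[C@H](O)[C@@H](CC(=O)OC(C)(C)C)[C@H](O[Si](C)(C)C(C)(C)C)[C@@H]1C(C)=C | intermediate
32 | hydroxy aldehyde (C10 CHO; C8 hydroxyl) | O=C[C@@]1(C)C[C@H](O)[C@@H](CC(=O)OC(C)(C)C)[C@H](O[Si](C)(C)C(C)(C)C)[C@@H]1C(C)=C | intermediate
33 | C10 vinyl alcohol (C8 hydroxyl; C7 CH2CO2t-Bu) | C=C[C@@]1(C)C[C@H](O)[C@@H](CC(=O)OC(C)(C)C)[C@H](O[Si](C)(C)C(C)(C)C)[C@@H]1C(C)=C | intermediate
34 | Mannich base (C11 bearing CH2NMe2; C11 epimers) | C=C[C@@]1(C)C[C@H](O)[C@@H](C(CN(C)C)C(=O)OC(C)(C)C)[C@H](O[Si](C)(C)C(C)(C)C)[C@@H]1C(C)=C | intermediate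
35 | trimethylammonium iodide of 34 | C=C[C@@]1(C)C[C@H](O)[C@@H](C(C[N+](C)(C)C)C(=O)OC(C)(C)C)[C@H](O[Si](C)(C)C(C)(C)C)[C@@H]1C(C)=C.[I-] | intermediate
36 | tert-butyl acrylate alcohol (C7 C(=CH2)CO2t-Bu; C8 hydroxyl) | C=C[C@@]1(C)C[C@H](O)[C@@H](C(=C)C(=O)OC(C)(C)C)[C@H](O[Si](C)(C)C(C)(C)C)[C@@H]1C(C)=C | intermediate
37 | 3-methyl-2(5H)-furanone | CC1=CCOC1=O | starting material
38 | sodium (Z)-4-hydroxy-2-methylbut-2-enoate | [Na+].[O-]C(=O)/C(C)=C\CO | intermediate
39 | 4-methoxybenzyl (Z)-4-hydroxy-2-methylbut-2-enoate | COc1ccc(COC(=O)/C(C)=C\CO)cc1 | intermediate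
40 | 4-methoxybenzyl (Z)-4-acetoxy-2-methylbut-2-enoate | COc1ccc(COC(=O)/C(C)=C\COC(C)=O)cc1 | intermediate
41 | (Z)-4-acetoxy-2-methylbut-2-enoic acid | OC(=O)/C(C)=C\COC(C)=O | intermediate
42 | mixed anhydride of 41 with 2,4,6-trichlorobenzoic acid | O=C(OC(=O)/C(C)=C\COC(C)=O)c1c(Cl)cc(Cl)cc1Cl | intermediate
43 | C8 (Z)-4-acetoxy-2-methylbut-2-enoate with C7 tert-butyl acrylate, C6 OTBS, C5 isopropenyl, C10 vinyl/methyl | C=C[C@@]1(C)C[C@H](OC(=O)/C(C)=C\COC(C)=O)[C@@H](C(=C)C(=O)OC(C)(C)C)[C@H](O[Si](C)(C)C(C)(C)C)[C@@H]1C(C)=C | intermediate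
44 | C15 alcohol (C5 3-hydroxyprop-1-en-2-yl; C6 OTBS; tert-butyl acrylate) | C=C[C@@]1(C)C[C@H](OC(=O)/C(C)=C\COC(C)=O)[C@@H](C(=C)C(=O)OC(C)(C)C)[C@H](O[Si](C)(C)C(C)(C)C)[C@@H]1C(=C)CO | intermediate
45 | diol tert-butyl ester (C6 and C15 hydroxyls free) | C=C[C@@]1(C)C[C@H](OC(=O)/C(C)=C\COC(C)=O)[C@@H](C(=C)C(=O)OC(C)(C)C)[C@H](O)[C@@H]1C(=C)CO | intermediate
46 | tris(trimethylsilyl) derivative (silyl ester at C12, silyl ethers at O6 and O15) | C=C[C@@]1(C)C[C@H](OC(=O)/C(C)=C\COC(C)=O)[C@@H](C(=C)C(=O)O[Si](C)(C)C)[C@H](O[Si](C)(C)C)[C@@H]1C(=C)CO[Si](C)(C)C | intermediate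
47 | CNP0261293.4: 8-O-[(Z)-4-acetoxy-2-methylbut-2-enoyl]-6,15-dihydroxyelema-1,3,11(13)-trien-12-oic acid, with C14, the C5 chain, O6 and O8 on one ring face and the C7 chain and vinyl group on the other | C=C[C@@]1(C)C[C@H](OC(=O)/C(C)=C\COC(C)=O)[C@@H](C(=C)C(=O)O)[C@H](O)[C@@H]1C(=C)CO | target

## Step count and least certain steps

Total: 30 steps. Longest linear sequence: 28 steps (steps 1–24 and 27–30); steps 25–26 make the side-chain acid.

**Step 14 (key step).** Methylene transfer to C10 may be slow, because the pseudoaxial C5 ester shields the very face to which the alkoxide directs the reagent. The result would be incomplete conversion or loss of facial selectivity through the undirected pathway.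

Fallback: ester **18** is reduced with DIBAL-H to the allylic diol F1. In F1 the C5 substituent is itself a homoallylic zinc alkoxide on the reacting face, so it directs instead of blocking. Cyclopropanation of F1 with Et2Zn/CH2I2 under double alkoxide direction should give the cyclopropyl diol F2. Selective oxidation of its primary alcohol (TEMPO, NaOCl cat., NaClO2, buffered MeCN) gives the hydroxy acid F3. Excess MeLi converts F3 into methyl ketone **23**, where the route is rejoined.

**Step 18.** The C7 enolate may expel the C6 silyloxy group (β-elimination), or alkylation at the hindered C7 may be too slow to compete with proton transfer.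

Fallback: ketone **25** is condensed with 1,1-dimethylhydrazine to the dimethylhydrazone F4. Its azaenolate (LDA) is more nucleophilic and is alkylated by **26** at −78 °C to the alkylated hydrazone F5. Buffered hydrolysis (aqueous oxalic acid, two-phase) returns ketone **28**.

**Step 21.** Hydride delivery from the C1 hydroxyl through a seven-membered transition state may be too slow, or the substrate may rest as the bridged hemiketal. Forcing would then bring in undirected, unselective reduction.

Fallback: stereocontrol is moved from intramolecular delivery to thermodynamic control, one step earlier. Ketone **29** (C1 still silylated) is reduced with SmI2/H2O/Et3N in THF. The ketyl-derived carbanion is protonated to the more stable equatorial alcohol, because the axial epimer would be syn-diaxial to the C10 substituent. This gives the silyl ether alcohol F6, and selective desilylation with buffered HF·pyridine gives diol **31**.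

**Step 28.** Over-oxidation of the new allylic alcohol to the enal, competing attack at C5–H, or slow conversion next to the axial C5 position may lower the material throughput at a late stage.

Fallback: **43** is epoxidised with mCPBA at its only electron-rich alkene to the 2,2-disubstituted epoxide F7. Me3SiOTf/2,6-lutidine at −78 °C isomerises F7 (opening at the tertiary carbon, proton loss from the methyl group) to the allylic trimethylsilyl ether F8. The tert-butyl ester survives at this temperature. Mild acidic methanolysis of F8 gives **44**.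

**Step 30.** With O6 and O15 free before the Lewis-acid step, acyl migration from O8 to the 1,3-cis O6 or ionisation of the allylic acetate may compete with cleavage of the tert-butyl ester. Cleavage may also stay incomplete.

Fallback: the order of unveiling is reversed. **44**, still silylated at O6, is treated with Me3SiOTf/2,6-lutidine to give the silyl ester silyl ether F9 (not isolated). Aqueous work-up gives the C6-silylated acid F10, in which no hydroxyl is 1,3 to the C8 ester. HF·pyridine then removes the last silyl group to give **47**.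

## Further compounds

F1 | step 14 | allylic diol: 18 with the C5 ester reduced to CH2OH | CC(C)(C)[Si](C)(C)OCC1=C[C@H](O)C[C@H](O[Si](C)(C)C(C)(C)C)[C@@H]1CO
F2 | step 14 | cyclopropyl diol: 21 with CH2OH in place of the ester | CC(C)(C)[Si](C)(C)OC[C@]12C[C@@H]2[C@H](O)C[C@H](O[Si](C)(C)C(C)(C)C)[C@@H]1CO
F3 | step 14 | hydroxy acid: 21 with CO2H in place of the ester | CC(C)(C)[Si](C)(C)OC[C@]12C[C@@H]2[C@H](O)C[C@H](O[Si](C)(C)C(C)(C)C)[C@@H]1C(=O)O
F4 | step 18 | N,N-dimethylhydrazone of 25 | CC(C)(C)[Si](C)(C)OC[C@]12C[C@@H]2C(=NN(C)C)C[C@H](O[Si](C)(C)C(C)(C)C)[C@@H]1C(C)=C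
F5 | step 18 | C7-alkylated N,N-dimethylhydrazone | CC(C)(C)[Si](C)(C)OC[C@]12C[C@@H]2C(=NN(C)C)[C@@H](CC(=O)OC(C)(C)C)[C@H](O[Si](C)(C)C(C)(C)C)[C@@H]1C(C)=C
F6 | step 21 | C8 alcohol with C1 still silylated | CC(C)(C)[Si](C)(C)OC[C@@]1(C)C[C@H](O)[C@@H](CC(=O)OC(C)(C)C)[C@H](O[Si](C)(C)C(C)(C)C)[C@@H]1C(C)=C
F7 | step 28 | epoxide of the isopropenyl group of 43 (C4 epimers) | C=C[C@@]1(C)C[C@H](OC(=O)/C(C)=C\COC(C)=O)[C@@H](C(=C)C(=O)OC(C)(C)C)[C@H](O[Si](C)(C)C(C)(C)C)[C@@H]1C2(C)CO2
F8 | step 28 | C15 trimethylsilyl ether of 44 | C=C[C@@]1(C)C[C@H](OC(=O)/C(C)=C\COC(C)=O)[C@@H](C(=C)C(=O)OC(C)(C)C)[C@H](O[Si](C)(C)C(C)(C)C)[C@@H]1C(=C)CO[Si](C)(C)C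
F9 | step 30 | trimethylsilyl ester and C15 trimethylsilyl ether with O6 as tert-butyldimethylsilyl ether | C=C[C@@]1(C)C[C@H](OC(=O)/C(C)=C\COC(C)=O)[C@@H](C(=C)C(=O)O[Si](C)(C)C)[C@H](O[Si](C)(C)C(C)(C)C)[C@@H]1C(=C)CO[Si](C)(C)C
F10 | step 30 | C6-silylated acid (C12 acid and C15 hydroxyl free) | C=C[C@@]1(C)C[C@H](OC(=O)/C(C)=C\COC(C)=O)[C@@H](C(=C)C(=O)O)[C@H](O[Si](C)(C)C(C)(C)C)[C@@H]1C(=C)CO
A1 | alternative 1 | methyl coumalate | COC(=O)C1=COC(=O)C=C1
A2 | alternative 1 | isoprene | C=CC(C)=C
A3 | alternative 1 | bridged lactone adduct | C=C[C@@]1(C)C[C@@H]2OC(=O)[C@H]1C=C2C(=O)OC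
A4 | alternative 2 | enone aldehyde with C5 and C10 in place | C=C[C@@]([C@H](C=O)C(=C)CO[Si](C)(C)C(C)(C)C)(C)C/C=C/C(C)=O
A5 | alternative 2 | C8 boronate aldol | C=C[C@@]1(C)C[C@H](B2OC(C)(C)C(C)(C)O2)[C@@H](C(C)=O)[C@H](O)[C@@H]1C(=C)CO[Si](C)(C)C(C)(C)C
A6 | alternative 3 | bromo aldehyde with 2-(bromomethyl)acrylate terminus | C=C[C@@](C)(CC=O)[C@@H](C(=C)CO[Si](C)(C)C(C)(C)C)[C@@H](O[Si](C)(C)C(C)(C)C)C=C(CBr)C(=O)OCC[Si](C)(C)C
A7 | alternative 3 | cyclohexanol with free C8 hydroxyl and C7 acrylate | C=C[C@@]1(C)C[C@H](O)[C@@H](C(=C)C(=O)OCC[Si](C)(C)C)[C@H](O[Si](C)(C)C(C)(C)C)[C@@H]1C(=C)CO[Si](C)(C)C(C)(C)C
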